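The decalin is disconnected at the ring-fusion bond C5–C10 (drimane numbering). The key step exploits two features: C11 on C9 and C1 on C10 are cis across the C9–C10 bond, so they can be tied as a temporary γ-butyrolactone whose enolate carbon is C10, and C5 is β to the C3 ketone. Fluoride releases the lactone enolate from a silyl ketene acetal; it adds 6-exo to the (E)-C5=C4 enone, closing ring B and setting C10 and C5 from the single C9 stereocentre, and the C3–C4 enolate is methylated in the same flask. The precursor is a monocyclic lactone-derived ketene acetal with an acyclic dienone chain; ring A is closed afterwards by aldol addition.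

Key step: step 7

Remark: carbons are numbered as in drimane (ring A: C1–C5 and C10; ring B: C5–C10; C11 is the CH2O carbon on C9, C12 the methylidene carbon on C8); isofraxidin is taken to be commercially available.

Step 1
Reactants: 1 2,3-dibromoprop-1-ene; 2 allylmagnesium bromide
Product: 3 2-bromohexa-1,5-diene
Conditions: Et2O, 0 °C → rt
Reagents that add atoms: none
Why: SN2 coupling of the allyl Grignard reagent at the allylic C–Br bond, with the vinylic bromide inert, should give the bromodiene; no stereocentre is formed.

Step 2
Reactants: 3 2-bromohexa-1,5-diene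
Product: 6 potassium trifluoro(hexa-1,5-dien-2-yl)borate, via hexa-1,5-dien-2-yllithium 4 (not isolated), via lithium trimethoxyborate 5 (not isolated)
Conditions: t-BuLi (2.1 equiv), Et2O, −78 °C; B(OMe)3, −78 °C → rt; aq. KHF2
Reagents that add atoms: trimethyl borate COB(OC)OC; potassium hydrogen difluoride F.[F-].[K+]
Why: Bromine–lithium exchange, borylation of the vinyllithium and fluoride exchange should give the bench-stable alkenyltrifluoroborate; no stereocentre is formed.

Step 3
Reactants: 6 potassium trifluoro(hexa-1,5-dien-2-yl)borate; 7 furan-2(5H)-one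
Product: 8 (4R)-4-(hexa-1,5-dien-2-yl)oxolan-2-one
Conditions: [Rh(cod)2]BF4 (3 mol %), (R)-BINAP (3.3 mol %), 6 (2 equiv), toluene/H2O (20:1), 100 °C
Reagents that add atoms: none
Why: Rhodium-catalysed asymmetric 1,4-addition (Hayashi–Miyaura reaction), in which the alkenyl–rhodium species bearing (R)-BINAP inserts one enantioface of the butenolide and so sets the future C9 as (R), following the facial sense by which (S)-BINAP gives (S)-3-substituted cyclohexanones and the topologically equivalent lactones.

Step 4
Reactants: 8 (4R)-4-(hexa-1,5-dien-2-yl)oxolan-2-one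
Product: 10 (3S,4R)-4-(hexa-1,5-dien-2-yl)-3-methyloxolan-2-one, via lithium enolate 9 (not isolated)
Conditions: LiN(iPr)2, THF, −78 °C; MeI, −78 → −40 °C
Reagents that add atoms: iodomethane CI
Why: Lactone enolate alkylation anti to the C4 substituent should give the 3,4-trans methyl lactone; this centre (the future C10) is made planar again in step 5, so its configuration is of no consequence.

Step 5
Reactants: 10 (3S,4R)-4-(hexa-1,5-dien-2-yl)-3-methyloxolan-2-one
Product: 12 tert-butyl{[(4S)-4-(hexa-1,5-dien-2-yl)-3-methyl-4,5-dihydrofuran-2-yl]oxy}dimethylsilane, via lithium enolate 11 (not isolated)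
Conditions: LiN(iPr)2, THF, −78 °C; TBSCl, DMPU, −78 °C → rt
Reagents that add atoms: tert-butyl(chloro)dimethylsilane CC(C)(C)[Si](C)(C)Cl
Why: O-silylation of the lithium enolate stores the C10 nucleophile as a neutral, tetrasubstituted silyl ketene acetal before the enolisable ketone is introduced; the C9 stereocentre is untouched.

Step 6
Reactants: 12 tert-butyl{[(4S)-4-(hexa-1,5-dien-2-yl)-3-methyl-4,5-dihydrofuran-2-yl]oxy}dimethylsilane; 13 3-methylbut-3-en-2-one
Product: 14 (3E)-7-[(3S)-5-{[tert-butyl(dimethyl)silyl]oxy}-4-methyl-2,3-dihydrofuran-3-yl]-3-methylocta-3,7-dien-2-one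
Conditions: second-generation Hoveyda–Grubbs catalyst (5 mol %), 13 (5 equiv), CH2Cl2, 40 °C
Reagents that add atoms: none
Why: Olefin cross-metathesis of the monosubstituted terminal alkene with the electron-poor 1,1-disubstituted enone should give the (E)-trisubstituted enone, the hindered C8 methylidene group and the tetrasubstituted ketene acetal being inert toward the ruthenium carbene.

Step 7
Reactants: 14 (3E)-7-[(3S)-5-{[tert-butyl(dimethyl)silyl]oxy}-4-methyl-2,3-dihydrofuran-3-yl]-3-methylocta-3,7-dien-2-one
Product: 18 (3aS,7R,7aR)-7a-methyl-7-(2-methyl-3-oxobutan-2-yl)-4-methylidene-3a,4,5,6,7,7a-hexahydro-2-benzofuran-1(3H)-one, via sulfonium lactone enolate 15 (not isolated), via silyl enol ether 16 (not isolated), via sulfonium ketone enolate 17 (not isolated)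
Conditions: (Me2N)3S+ Me3SiF2− (TASF, 0.1 equiv), THF, −78 → −30 °C; then MeI (5 equiv), TASF (1.1 equiv), −30 → 0 °C
Reagents that add atoms: iodomethane CI
Why: Catalytic fluoride removes the silyl group from the ketene acetal and the free lactone enolate (nucleophilic at C10) adds to C5 of the tethered (E)-enone, the resulting C3–C4 enolate being silylated by the next ketene acetal (chain transfer) until all substrate is cyclised, after which stoichiometric fluoride regenerates this regiodefined enolate and iodomethane alkylates it at C4 to complete the gem-dimethyl group. The closest known reaction type is the fluoride-catalysed Mukaiyama–Michael addition of silyl ketene acetals to enones with in situ alkylation of the adduct enolate. Ring B is closed in the 6-exo-trig mode by the new C5–C10 bond. The quaternary centre C10 is controlled by the C9 stereocentre through the planar five-membered enolate: the C8 tether can reach only the face it occupies, so the lactone ends cis-fused, which places the C10 methyl group cis to H9 and C11 axial on ring B. C5 is set by a chair transition state with the enone arm equatorial, because the axial alternative would collide with the axial C11, so H5 ends trans to the C10 methyl group and C1 and C4 end trans-diequatorial for the later closure of ring A. The step needs chemoselective generation of the lactone enolate next to an enolisable methyl ketone, which the silicon–fluoride trigger secures without any base, and C- rather than O-methylation, which the soft electrophile iodomethane favours.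

Step 8
Reactants: 18 (3aS,7R,7aR)-7a-methyl-7-(2-methyl-3-oxobutan-2-yl)-4-methylidene-3a,4,5,6,7,7a-hexahydro-2-benzofuran-1(3H)-one
Product: 21 (4aR,5S,8aS)-4-hydroxy-5-(hydroxymethyl)-1,1,4a-trimethyl-6-methylideneoctahydronaphthalen-2(1H)-one, via lithium enolate 19 (not isolated), via aluminium lactolate 20 (not isolated)
Conditions: LiN(SiMe3)2 (1.1 equiv), THF, −78 °C; iBu2AlH (1.2 equiv), −78 °C; warm to −20 °C; aq. potassium sodium tartrate
Reagents that add atoms: none
Why: The only acidic site of 18 is the acetyl methyl group (C2), so its lithium enolate protects the ketone while iBu2AlH reduces the lactone to the aluminium lactolate, and on warming this opens to the C1 aldehyde, which the enolate captures in an intramolecular aldol addition that closes ring A trans-fused (C1 and C4 are diequatorial on ring B) and creates an inconsequential C1 carbinol centre that step 9 removes.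

Step 9
Reactants: 21 (4aR,5S,8aS)-4-hydroxy-5-(hydroxymethyl)-1,1,4a-trimethyl-6-methylideneoctahydronaphthalen-2(1H)-one
Product: 23 [(1S,4aS,8aR)-5,5,8a-trimethyl-2-methylidene-6-oxo-1,2,3,4,4a,5,6,8a-octahydronaphthalen-1-yl]methyl methanesulfonate, via bis-mesylate 22 (not isolated)
Conditions: MsCl (3 equiv), Et3N (6 equiv), CH2Cl2, 0 °C → rt
Reagents that add atoms: methanesulfonyl chloride CS(=O)(=O)Cl
Why: Sulfene-mediated mesylation of both hydroxyl groups followed by E1cB elimination of the β-mesyloxy ketone should give the C1=C2 enone while the primary C11 mesylate survives, so the C11 oxygen is never a free alcohol next to the enone and cannot add back to C1 by oxa-Michael reaction; no stereocentre is touched.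

Step 10
Reactants: 23 [(1S,4aS,8aR)-5,5,8a-trimethyl-2-methylidene-6-oxo-1,2,3,4,4a,5,6,8a-octahydronaphthalen-1-yl]methyl methanesulfonate; 24 isofraxidin
Product: 25 7-{[(1S,4aS,8aR)-5,5,8a-trimethyl-2-methylidene-6-oxo-1,2,3,4,4a,5,6,8a-octahydronaphthalen-1-yl]methoxy}-6,8-dimethoxy-2H-chromen-2-one
Conditions: Cs2CO3, Bu4NI (cat.), DMF, 60 °C
Reagents that add atoms: none
Why: Williamson ether synthesis, in which the cesium phenoxide of isofraxidin displaces the primary C11 mesylate by SN2; the enone mesylate has no enolisable hydrogen (C4 and C10 are quaternary) and C9 is not involved, so the configuration is retained.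

Compound list
1 | 2,3-dibromoprop-1-ene | C=C(Br)CBr | starting material
2 | allylmagnesium bromide (solution in Et2O) | C=CC[Mg]Br | starting material
3 | 2-bromohexa-1,5-diene | C=CCCC(Br)=C | intermediate
4 | hexa-1,5-dien-2-yllithium | [Li]C(=C)CCC=C | intermediate
5 | lithium trimethoxy(hexa-1,5-dien-2-yl)borate | [Li+].CO[B-](OC)(OC)C(=C)CCC=C | intermediate
6 | potassium trifluoro(hexa-1,5-dien-2-yl)borate | [K+].F[B-](F)(F)C(=C)CCC=C | intermediate
7 | furan-2(5H)-one | O=C1C=CCO1 | starting material
8 | (4R)-4-(hexa-1,5-dien-2-yl)oxolan-2-one | O=C1C[C@H](C(=C)CCC=C)CO1 | intermediate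
9 | lithium enolate of 8 | [Li]OC1=C[C@H](C(=C)CCC=C)CO1 | intermediate
10 | (3S,4R)-4-(hexa-1,5-dien-2-yl)-3-methyloxolan-2-one (3,4-trans) | O=C1OC[C@@H](C(=C)CCC=C)[C@@H]1C | intermediate
11 | lithium enolate of 10 | CC1=C(O[Li])OC[C@H]1C(=C)CCC=C | intermediate
12 | tert-butyl{[(4S)-4-(hexa-1,5-dien-2-yl)-3-methyl-4,5-dihydrofuran-2-yl]oxy}dimethylsilane | CC1=C(O[Si](C)(C)C(C)(C)C)OC[C@H]1C(=C)CCC=C | intermediate
13 | 3-methylbut-3-en-2-one | CC(=O)C(C)=C | starting material
14 | (3E)-7-[(3S)-5-{[tert-butyl(dimethyl)silyl]oxy}-4-methyl-2,3-dihydrofuran-3-yl]-3-methylocta-3,7-dien-2-one | CC1=C(O[Si](C)(C)C(C)(C)C)OC[C@H]1C(=C)CC/C=C(\C)C(C)=O | intermediate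
15 | tris(dimethylamino)sulfonium lactone enolate formed from 14 | CC1=C([O-])OC[C@H]1C(=C)CC/C=C(\C)C(C)=O.CN(C)[S+](N(C)C)N(C)C | intermediate
16 | tert-butyldimethylsilyl C3–C4 enol ether of the cyclised cis-fused lactone (H9 cis to the C10 methyl, H5 trans to it) | C=C1CC[C@H](C(C)=C(C)O[Si](C)(C)C(C)(C)C)[C@@]2(C)C(=O)OC[C@@H]12 | intermediate
17 | tris(dimethylamino)sulfonium C3–C4 enolate of the cyclised lactone | C=C1CC[C@H](C(C)=C(C)[O-])[C@@]2(C)C(=O)OC[C@@H]12.CN(C)[S+](N(C)C)N(C)C | intermediate
18 | (3aS,7R,7aR)-7a-methyl-7-(2-methyl-3-oxobutan-2-yl)-4-methylidene-3a,4,5,6,7,7a-hexahydro-2-benzofuran-1(3H)-one | C=C1CC[C@H](C(C)(C)C(C)=O)[C@@]2(C)C(=O)OC[C@@H]12 | intermediate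
19 | lithium enolate of the methyl ketone of 18 | C=C1CC[C@H](C(C)(C)C(=C)O[Li])[C@@]2(C)C(=O)OC[C@@H]12 | intermediate
20 | diisobutylaluminium lactolate of 19 (lactol carbon as a mixture) | C=C1CC[C@H](C(C)(C)C(=C)O[Li])[C@@]2(C)C(O[Al](CC(C)C)CC(C)C)OC[C@@H]12 | intermediate
21 | (4aR,5S,8aS)-4-hydroxy-5-(hydroxymethyl)-1,1,4a-trimethyl-6-methylideneoctahydronaphthalen-2(1H)-one (both C4 epimers) | C=C1CC[C@@H]2C(C)(C)C(=O)CC(O)[C@@]2(C)[C@H]1CO | intermediate
22 | bis(methanesulfonate) of 21 | C=C1CC[C@@H]2C(C)(C)C(=O)CC(OS(C)(=O)=O)[C@@]2(C)[C@H]1COS(C)(=O)=O | intermediate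
23 | [(1S,4aS,8aR)-5,5,8a-trimethyl-2-methylidene-6-oxo-1,2,3,4,4a,5,6,8a-octahydronaphthalen-1-yl]methyl methanesulfonate | C=C1CC[C@@H]2C(C)(C)C(=O)C=C[C@@]2(C)[C@H]1COS(C)(=O)=O | intermediate
24 | isofraxidin (7-hydroxy-6,8-dimethoxy-2H-chromen-2-one) | COc1cc2ccc(=O)oc2c(OC)c1O | starting material
25 | 7-{[(1S,4aS,8aR)-5,5,8a-trimethyl-2-methylidene-6-oxo-1,2,3,4,4a,5,6,8a-octahydronaphthalen-1-yl]methoxy}-6,8-dimethoxy-2H-chromen-2-one | C=C1CC[C@@H]2C(C)(C)C(=O)C=C[C@@]2(C)[C@H]1COc1c(OC)cc2ccc(=O)oc2c1OC | target

Total step count: 10. Longest linear sequence: 10 steps (1 and 2 to 25); 7, 13 and 24 enter as purchased materials.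

Steps most likely to fail

Step 7 (key step). Proton transfer from the methyl ketone to the free enolate may stop the chain, silyl transfer to the hindered adduct enolate may be slow, a boat-like transition state may erode the selectivity at C5, and O-methylation may compete. The fallback changes the acceptor and the way the enolate is made; it sets out from 10, by-passes steps 5 and 6, and comes back at 18. Compound 10 is cross-metathesised (catalyst of step 6) with S-ethyl 2-methylprop-2-enethioate F1, made from methacryloyl chloride and ethanethiol with Et3N, to give the (E)-enethioate lactone F2. Because the thioester has no acidic α-hydrogen, LiN(iPr)2 (THF, −78 °C) deprotonates the lactone directly; the lithium enolate closes ring B by the same 6-exo Michael addition and MeI traps the thioester enolate, giving the thioester lactone F3. Me2CuLi (Et2O, −78 °C) then converts the thioester into the methyl ketone 18.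

Step 8. The enolate may be acylated by the lactone carbonyl (Claisen-type closure to a 1,3-dione) before the hydride arrives, or the released aldehyde may be over-reduced. The fallback closes ring A on the cyclic oxocarbenium ion instead of the free aldehyde and removes the ring oxygen from C1 afterwards; it sets out from 18 and comes back at 25. The ketone is masked as the silyl enol ether F4 (LiN(iPr)2 with TBSCl present, THF, −78 °C). Reduction with iBu2AlH at −78 °C and quenching of the lactolate with Ac2O, pyridine and DMAP gives the lactol acetate F5. BF3·OEt2 (CH2Cl2, −78 °C) ionises the acetate and the enol ether adds to the oxocarbenium ion, giving the cyclic ether ketone F6 with a C1–O–C11 bridge. Me2BBr (CH2Cl2, −78 → 0 °C) cleaves this ether by bromide attack at the primary C11, giving the bromo aldol F7. MsCl and Et3N dehydrate it to the bromo enone F8, which is etherified with 24 under the conditions of step 10 to give 25.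

Step 10. Substitution at the β-branched, axial C11 centre by a di-ortho-substituted phenoxide may be slow, with competing elimination toward C9. The fallback activates the alcohol as an oxyphosphonium ion and forms the enone last; it sets out from 21 and comes back at 25. Mitsunobu etherification of the primary hydroxyl of 21 with 24 (PPh3, DIAD, THF, 0 °C → rt) should give the aryl ether aldol F9, the hindered secondary hydroxyl staying free. MsCl and Et3N then remove that hydroxyl by mesylation and E1cB elimination to give 25.

Further compounds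
F1 | step 7 | S-ethyl 2-methylprop-2-enethioate | CCSC(=O)C(C)=C
F2 | step 7 | S-ethyl (2E)-2-methyl-6-[(3R,4S)-4-methyl-5-oxooxolan-3-yl]hepta-2,6-dienethioate | O=C1OC[C@@H](C(=C)CC/C=C(\C)C(=O)SCC)[C@@H]1C
F3 | step 7 | S-ethyl thioester analogue of 18 (C(=O)SEt in place of the acetyl group, same configuration) | C=C1CC[C@H](C(C)(C)C(=O)SCC)[C@@]2(C)C(=O)OC[C@@H]12
F4 | step 8 | tert-butyldimethylsilyl enol ether of the methyl ketone of 18 | C=C1CC[C@H](C(C)(C)C(=C)O[Si](C)(C)C(C)(C)C)[C@@]2(C)C(=O)OC[C@@H]12
F5 | step 8 | lactol acetate of F4 (anomers) | C=C1CC[C@H](C(C)(C)C(=C)O[Si](C)(C)C(C)(C)C)[C@@]2(C)C(OC(C)=O)OC[C@@H]12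
F6 | step 8 | tricyclic ether ketone (drimane skeleton, 3-ketone, C1–O–C11 ether bridge cis-fused to rings A and B) | C=C1CC[C@@H]2C(C)(C)C(=O)C[C@H]3OC[C@@H]1[C@@]23C
F7 | step 8 | bromo aldol (1-hydroxy, 11-bromo, 3-ketone) | C=C1CC[C@@H]2C(C)(C)C(=O)C[C@@H](O)[C@@]2(C)[C@H]1CBr
F8 | step 8 | bromo enone (11-bromo analogue of 23) | C=C1CC[C@@H]2C(C)(C)C(=O)C=C[C@@]2(C)[C@H]1CBr
F9 | step 10 | aryl ether aldol (1-hydroxy-1,2-dihydro analogue of 25, C1 epimers) | C=C1CC[C@@H]2C(C)(C)C(=O)CC(O)[C@@]2(C)[C@H]1COc1c(OC)cc2ccc(=O)oc2c1OC
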